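Readings and results come from a simulation with constants of no real substance.

The vessel is closed, stirred and held at one temperature, and inside it J turns into E, D, L and Z.

| flask | J | X | G | temperature | remark | time |
|---|---|---|---|---|---|---|
| dusk | 13 mM | 18 mM | 60 mM | 20 °C | run made earlier |  |
| midnight | 30 mM | 18 mM | 60 mM | 39 °C | run made earlier |  |
| spring | 20 mM | 36 mM | 60 mM | 20 °C | run made earlier |  |
| west | 20 mM | 18.0 mM | 60.0 mM | 35 °C |  | 50 h |
| north-east | 20 mM | 18.0 mM | 60.0 mM | 43 °C |  | 50 h |

| run | time / h | Z / % | L / % | E / % | D / % | J / % |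
|---|---|---|---|---|---|---|
| dusk | 5.00 | 0 | 1.0 | 2.2 | 0.3 | 96.8 |
| dusk | 12.0 | 0.3 | 1.8 | 2.1 | 2.4 | 93.4 |
| dusk | 25.0 | 0.5 | 4.4 | 1.9 | 3.6 | 89.9 |
| dusk | 60.0 | 0 | 12.0 | 1.9 | 4.6 | 81.3 |
| midnight | 2.50 | 0.3 | 2.5 | 4.1 | 2.6 | 91.9 |
| midnight | 6.00 | 0 | 7.8 | 2.8 | 4.3 | 84.1 |
| midnight | 12.0 | 0.6 | 13.3 | 3.4 | 5.3 | 76.1 |
| midnight | 30.0 | 3.0 | 30.0 | 2.7 | 3.6 | 60.0 |
| spring | 5.00 | 0.1 | 1.1 | 1.5 | 1.4 | 96.5 |
| spring | 12.0 | 0 | 2.4 | 1.7 | 2.8 | 92.8 |
| spring | 25.0 | 0 | 4.1 | 2.5 | 5.8 | 87.2 |
| spring | 60.0 | 0.4 | 11.0 | 2.2 | 8.3 | 77.4 |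

(standard deviation of a reading: 0.5 percentage points)

- a species is counted by the J in it: one Z counts as two

- which of these there is most of at the end, counted by the J in it, west (E / D / Z / L / J)
- which of these there is most of at the end, counted by the J in it, north-east (E / D / Z / L / J)
- the largest of these amounts at the end, in percent of the J charged, west
- the largest of these amounts at the end, in percent of the J charged, north-east

I begin with X, charged at 18.0 mM in west and north-east against 20 mM of J. If D and Z both carry X, its balance is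

c_X(start) − c_X = c_D + c_Z

At the last midnight reading that comes to 1.53 mM of 18 mM, so X is far from spent. Spring has twice the X of dusk, though a different J, and at 60.0 h L reads 11.0% against 12.0%.

Now the ladder, fastest first. At dusk E reads nearly level from the first reading, 2.2% at 5.00 h and 1.9% at 60.0 h. D is slower, climbing at dusk to 4.6% at 60.0 h. At midnight it reads 5.3% at 12.0 h and 3.6% at 30.0 h, so in that run it is a passing pool. Next comes the slow drain of J, which I read from J itself at the last reading of dusk and of midnight, both run with the X and G of the new flasks: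

k(dusk) = ln(1/J share)/t = 0.00345 /h

k(midnight) = 0.0170 /h

Last comes Z, which reaches 3.0% at the final midnight reading. I take ln k as straight in temperature and set aside that the two runs differ in J as well:

k(T) = k(dusk) · (k(midnight)/k(dusk))^((T − T_dusk)/(T_midnight − T_dusk))

west: 0.0122 /h

north-east: 0.0238 /h

I carry this drain constant, the pseudo-first-order constant of J's disappearance at the flask's temperature. With J = exp(−kt), I reckon that west keeps J at 54.4%, more than everything else together. For north-east I reckon J at 30.4%. Taking off midnight's last readings of E, D and Z leaves my estimate of L in north-east at 60.3%.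

The forecast names J at 60% (53% to 68%) for west and L at 47% (38% to 56%) for north-east, on the ground: “Most of the J loss after the first hours goes to L”. My species are the same, but my numbers differ.

West ends with J at 55.9%, and north-east with L at 56.2%, above the forecast's range.

    J + D → Z (k = 0.340 /M/h, Ea = 80.0 kJ/mol)
    X + E ⇌ D (K = 100 /M, k = 20.0 /M/h, Ea = 49.0 kJ/mol, ΔH = −16.0 kJ/mol)
    J ⇌ E (K = 0.0420, k = 0.0990 /h, Ea = 110 kJ/mol, ΔH = 11.0 kJ/mol)
    G + E → L (k = 4.80 /M/h, Ea = 53.0 kJ/mol)
    (constants at 35 °C)

Against these stand my 54.4% and 60.3%. The drain constant now goes to a repeat of west at 10 °C: k = 0.00149 /h, so after 50 h I reckon J at 92.8%. That flask ends with E at 1.36%, D at 2.39% and J at 93.6%.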